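**Retrosynthetic overview**

1. The target is cut at the central CH2–CH2 bond into two C15 halves that differ only at the isopropenyl-bearing carbon. The left half (cyclopentanol 1S,2S,5R, OH cis to isopropenyl) is allyl sulfone 29; the right half (1S,2S,5S, OH trans) is allyl chloride 40. Julia-type alkylation and desulfonylation join them.
2. Each oxane is closed by O–CH2 etherification onto a (Z)-2-ene-1,4-diol unmasked from a 3-substituted furan. Its carbinol carbon comes from syn-directed reduction of a β-hydroxy ketone made by Fukuyama coupling.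
3. Each cyclopentane comes from a radical [3+2] annulation of one aldol-derived α-bromo imide (10) with ethylene. It forms C2–C3 and C4–C5 of the cyclopentan-1-ol (C3 and C4 are the ethylene carbons) in one operation and creates the isopropenyl group by loss of silicon.
4. Enabling feature: in the left cyclopentanol the hydroxyl oxygen on C1 and the CH2 end of the isopropenyl group on C5 are cis and four bonds apart (O–C1–C5–C–CH2). A SiMe2 unit can therefore tie them into a 1-oxa-2-silacyclohex-4-ene, a cyclic allylsilane that accepts a radical at C5 and then expels silicon. C2 lies between this carbinol and the oxygen-bearing oxane carbon (aldol-type 1,3-dioxygenation), so it can be a carbonyl-stabilised radical. Tether on gives the cis ring (left); tether off gives the trans ring (right).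
5. Ring order in each half: temporary oxasiline (step 5), then cyclopentane (steps 6 and 16), then oxane (steps 14 and 21); the halves are joined in steps 22 and 23.

Key step: step 6

Remark: the carbon α to the acyl group (C2 of the cyclopentanols) is not controlled in the annulations; it is set by equilibration in steps 10 and 17.

**Route**

Step 1
Reactants: 1 2-methylallylmagnesium chloride; 2 dichlorodimethylsilane
Product: 3 chlorodimethyl(2-methylallyl)silane
Conditions: Me2SiCl2 (3 equiv), Et2O, 0 °C → rt; distillation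
Reagents that add atoms: none
Why: Substitution at silicon by the allylic Grignard reagent, the excess of Me2SiCl2 holding the reaction at monosubstitution.

Step 2
Reactants: 4 (R)-4-benzyloxazolidin-2-one; 5 bromoacetyl bromide
Product: 6 (R)-4-benzyl-3-(bromoacetyl)oxazolidin-2-one
Conditions: n-BuLi, THF, −78 °C; then 5, −78 → 0 °C
Reagents that add atoms: none
Why: N-Acylation of the lithiated oxazolidinone by the acid bromide, which is far more reactive than the alkyl bromide.

Step 3
Reactants: 6 (R)-4-benzyl-3-(bromoacetyl)oxazolidin-2-one; 7 acrolein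
Product: 8 (R)-4-benzyl-3-[(2R,3S)-2-bromo-3-hydroxypent-4-enoyl]oxazolidin-2-one
Conditions: Bu2BOTf, Et3N, CH2Cl2, −78 °C; 7, −78 → 0 °C; then pH 7 buffer, MeOH, H2O2, 0 °C
Reagents that add atoms: none
Why: Evans syn-aldol addition of the Z boron enolate through a closed chair transition state with the auxiliary carbonyl turned away should set the carbinol centre (3S), which becomes the ring carbinol of both cyclopentanols, while the bromide-bearing C2 serves only as a radical precursor.

Step 4
Reactants: 8 (R)-4-benzyl-3-[(2R,3S)-2-bromo-3-hydroxypent-4-enoyl]oxazolidin-2-one; 3 chlorodimethyl(2-methylallyl)silane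
Product: 9 dimethyl(2-methylallyl)silyl ether of 8
Conditions: imidazole, CH2Cl2, 0 °C
Reagents that add atoms: none
Why: O-Silylation with a chlorosilane and imidazole, a base too weak to close the bromohydrin to an epoxide.

Step 5
Reactants: 9 dimethyl(2-methylallyl)silyl ether of 8
Product: 10 (R)-4-benzyl-3-{(2R)-bromo[(6S)-2,2,4-trimethyl-3,6-dihydro-2H-1,2-oxasilin-6-yl]acetyl}oxazolidin-2-one
Conditions: second-generation Grubbs catalyst (5 mol %), CH2Cl2 (0.01 M), 40 °C
Reagents that add atoms: none
Why: Ring-closing metathesis between the vinyl group and the 1,1-disubstituted alkene of the methallylsilane closes the six-membered silyl ether, whose ring forces the new trisubstituted alkene to be Z.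

Step 6
Reactants: 10 (R)-4-benzyl-3-{(2R)-bromo[(6S)-2,2,4-trimethyl-3,6-dihydro-2H-1,2-oxasilin-6-yl]acetyl}oxazolidin-2-one; 11 ethylene
Product: 14 (R)-4-benzyl-3-{[(2S,3R)-2-hydroxy-3-(prop-1-en-2-yl)cyclopentyl]carbonyl}oxazolidin-2-one (C1 epimers; OH cis to isopropenyl), via bicyclic tertiary bromide 12 (not isolated), via bromodimethylsilyl ether 13 (not isolated)
Conditions: ethylene (5 bar), fac-Ir(ppy)3 (1 mol %), 2,6-lutidine, MeCN (0.05 M), blue LEDs, 20 °C; then HF·pyridine, pyridine, THF, 0 °C
Reagents that add atoms: none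
Why: Photoexcited fac-Ir(ppy)3 reduces the C–Br bond of 10 to the imide-stabilised radical at C2, which adds to ethylene (Kharasch-type addition, bond C2–C3); the primary radical then closes 5-exo-trig onto the CH= carbon of the oxasiline (bond C4–C5) to give a tertiary β-silyl radical, which takes up bromine (atom transfer from 10, or oxidation by tetravalent iridium and capture by bromide) to give 12, whose β-bromosilane unit collapses to the isopropenyl group and the O–SiMe2Br ether 13, cleaved by HF·pyridine. The closest known reaction type is the atom-transfer radical [3+2] annulation of but-3-enyl radicals from α-halocarbonyl compounds with alkenes, combined with the Peterson-type β-elimination of β-halosilanes. The only ring closed is the cyclopentane, by 5-exo-trig attack; the six-membered Si–O tether holds the carbinol oxygen in the plane of the acceptor alkene, so the new ring must be cis-fused to the oxasiline and the isopropenyl carbon ends up cis to the oxygen, while the carbinol centre itself comes unchanged from the aldol of step 3. C2 is formed in the intermolecular step without reliable control and is equilibrated in step 10. The step needs capture of the C2 radical by ethylene before 3-exo closure with 1,2-alkenyl shift or hydrogen abstraction (5 bar of ethylene, 20 °C, MeCN as a poor hydrogen donor), ring closure before a second ethylene adds (the 5-exo closure is unimolecular and fast), and 5-exo rather than 6-endo attack (the CH= carbon is unsubstituted and attack there gives the tertiary β-silyl radical); the bromide rather than the iodide is chosen so that halogen transfer does not outrun the cyclization.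

Step 7
Reactants: 15 3-bromofuran; 16 oxirane
Product: 18 2-(furan-3-yl)ethanol, via furan-3-yllithium 17 (not isolated)
Conditions: n-BuLi, THF, −78 °C; 16, BF3·OEt2, −78 °C
Reagents that add atoms: none
Why: Bromine–lithium exchange at −78 °C (cold enough to prevent migration of lithium to C2 of the furan) and BF3-assisted SN2 opening of oxirane.

Step 8
Reactants: 18 2-(furan-3-yl)ethanol
Product: 19 3-(2-iodoethyl)furan
Conditions: I2, PPh3, imidazole, CH2Cl2, 0 °C → rt
Reagents that add atoms: iodine, II
Why: Appel-type iodination of the primary alcohol via its alkoxyphosphonium salt (SN2).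

Step 9
Reactants: 19 3-(2-iodoethyl)furan
Product: 20 [2-(furan-3-yl)ethyl]zinc iodide (titrated THF solution)
Conditions: Zn dust (activated with cat. 1,2-dibromoethane and TMSCl), LiCl, THF, 40 °C
Reagents that add atoms: zinc, [Zn]
Why: Direct insertion of LiCl-activated zinc into the primary C–I bond gives the alkylzinc halide, towards which the furan ring is inert.

Step 10
Reactants: 14 (R)-4-benzyl-3-{[(2S,3R)-2-hydroxy-3-(prop-1-en-2-yl)cyclopentyl]carbonyl}oxazolidin-2-one (C1 epimers; OH cis to isopropenyl)
Product: 21 S-ethyl (1S,2S,3R)-2-hydroxy-3-(prop-1-en-2-yl)cyclopentane-1-carbothioate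
Conditions: EtSH, n-BuLi, THF, 0 °C; then DBU, rt; aq. NH4Cl
Reagents that add atoms: ethanethiol, CCS
Why: Lithium ethanethiolate cleaves the exocyclic imide carbonyl (acyl transfer to sulfur) and returns the auxiliary, and DBU then exchanges the acidic α-proton of the thioester so that C1 should settle with the acyl group trans to the neighbouring hydroxyl, the all-cis alternative being strongly disfavoured.

Step 11
Reactants: 21 S-ethyl (1S,2S,3R)-2-hydroxy-3-(prop-1-en-2-yl)cyclopentane-1-carbothioate; 20 [2-(furan-3-yl)ethyl]zinc iodide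
Product: 22 3-(furan-3-yl)-1-[(1S,2S,3R)-2-hydroxy-3-(prop-1-en-2-yl)cyclopentyl]propan-1-one
Conditions: 20 (3 equiv), PdCl2(PPh3)2 (5 mol %), toluene/THF, rt; aq. HCl work-up
Reagents that add atoms: none
Why: Fukuyama coupling, in which zerovalent palladium inserts into the C–S bond and the alkylzinc transfers its alkyl group, should give the ketone without over-addition and without touching the hydroxyl or the alkenes.

Step 12
Reactants: 22 3-(furan-3-yl)-1-[(1S,2S,3R)-2-hydroxy-3-(prop-1-en-2-yl)cyclopentyl]propan-1-one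
Product: 23 (1R)-3-(furan-3-yl)-1-[(1R,2S,3R)-2-hydroxy-3-(prop-1-en-2-yl)cyclopentyl]propan-1-ol
Conditions: Et2BOMe, THF/MeOH (4:1), −78 °C; NaBH4; then MeOH azeotrope
Reagents that add atoms: none
Why: Narasaka–Prasad reduction, in which the diethylboron chelate of the β-hydroxy ketone (trans-fused to the cyclopentane) is attacked axially by external hydride, should give the 1,3-syn diol and so the (R) carbinol that becomes C2 of the oxane.

Step 13
Reactants: 23 (1R)-3-(furan-3-yl)-1-[(1R,2S,3R)-2-hydroxy-3-(prop-1-en-2-yl)cyclopentyl]propan-1-ol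
Product: 26 (2Z)-2-{(3R)-3-hydroxy-3-[(1R,2S,3R)-2-hydroxy-3-(prop-1-en-2-yl)cyclopentyl]propyl}but-2-ene-1,4-diol, via furan endoperoxide 24 (not isolated), via cis-enedial 25 (not isolated)
Conditions: O2, tetraphenylporphyrin (cat.), visible light, CH2Cl2, −78 °C; Me2S, −78 → 0 °C; then CeCl3·7H2O, NaBH4, MeOH, −40 → 0 °C
Reagents that add atoms: dioxygen, O=O
Why: [4+2] Cycloaddition of singlet oxygen to the furan (much faster than its ene reaction with the 1,1-disubstituted alkene), reduction of the endoperoxide by Me2S and Luche reduction of the cis-enedial should give the (Z)-but-2-ene-1,4-diol, whose geometry is inherited from the furan ring.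

Step 14
Reactants: 26 (2Z)-2-{(3R)-3-hydroxy-3-[(1R,2S,3R)-2-hydroxy-3-(prop-1-en-2-yl)cyclopentyl]propyl}but-2-ene-1,4-diol
Product: 28 (1S,2S,5R)-2-[(2R,5Z)-5-(2-chloroethylidene)oxan-2-yl]-5-(prop-1-en-2-yl)cyclopentan-1-ol, via bis(allylic chloride) 27 (not isolated)
Conditions: MsCl, 2,4,6-collidine, LiCl, DMF, 0 °C; aqueous work-up; then NaH, THF (0.01 M), 0 °C → rt
Reagents that add atoms: lithium chloride, [Li+].[Cl-]; methanesulfonyl chloride, CS(=O)(=O)Cl
Why: Chloride displacement of the two primary allylic mesylates (the secondary alcohols react much more slowly) is followed by Williamson etherification, in which the alkoxide of the side-chain carbinol closes the oxane by 6-exo-tet SN2 attack on the CH2Cl attached to the fully substituted alkene carbon, while the ring alkoxide could only form larger rings.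

Step 15
Reactants: 28 (1S,2S,5R)-2-[(2R,5Z)-5-(2-chloroethylidene)oxan-2-yl]-5-(prop-1-en-2-yl)cyclopentan-1-ol
Product: 29 (1S,2S,5R)-2-{(2R,5Z)-5-[2-(phenylsulfonyl)ethylidene]oxan-2-yl}-5-(prop-1-en-2-yl)cyclopentan-1-ol
Conditions: PhSO2Na, DMF, rt
Reagents that add atoms: sodium benzenesulfinate, [Na+].[O-]S(=O)c1ccccc1
Why: SN2 S-alkylation of benzenesulfinate by the primary allylic chloride, with retention of alkene position and geometry.

Step 16
Reactants: 10 (R)-4-benzyl-3-{(2R)-bromo[(6S)-2,2,4-trimethyl-3,6-dihydro-2H-1,2-oxasilin-6-yl]acetyl}oxazolidin-2-one; 11 ethylene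
Product: 32 (R)-4-benzyl-3-{[(2S,3S)-2-hydroxy-3-(prop-1-en-2-yl)cyclopentyl]carbonyl}oxazolidin-2-one (C1 epimers; OH trans to isopropenyl), via ring-opened fluorosilane 30 (not isolated), via tertiary bromide 31 (not isolated)
Conditions: HF·pyridine, pyridine, THF, 0 °C; NaHCO3 work-up, crude used; then ethylene (5 bar), fac-Ir(ppy)3 (1 mol %), 2,6-lutidine, MeCN, blue LEDs, 20 °C
Reagents that add atoms: none
Why: HF·pyridine cleaves the Si–O bond so that the tether is taken off, and the same Kharasch-type addition to ethylene, 5-exo-trig cyclization, bromine transfer and β-elimination of the β-bromosilane then run on the acyclic (Z)-allylsilane, where allylic 1,3-strain keeps the carbinol hydrogen in the alkene plane so that the ring should close on the face away from the hydroxyl and place the isopropenyl group trans to it (the carbon α to the imide is again left for the next step).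

Step 17
Reactants: 32 (R)-4-benzyl-3-{[(2S,3S)-2-hydroxy-3-(prop-1-en-2-yl)cyclopentyl]carbonyl}oxazolidin-2-one (C1 epimers; OH trans to isopropenyl)
Product: 33 S-ethyl (1S,2S,3S)-2-hydroxy-3-(prop-1-en-2-yl)cyclopentane-1-carbothioate
Conditions: EtSH, n-BuLi, THF, 0 °C; then DBU, rt; aq. NH4Cl
Reagents that add atoms: ethanethiol, CCS
Why: Thiolate cleavage of the imide followed by DBU-mediated exchange of the thioester α-proton should place the acyl group trans to the hydroxyl and cis to the isopropenyl group, the all-trans and most stable arrangement.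

Step 18
Reactants: 33 S-ethyl (1S,2S,3S)-2-hydroxy-3-(prop-1-en-2-yl)cyclopentane-1-carbothioate; 20 [2-(furan-3-yl)ethyl]zinc iodide
Product: 34 3-(furan-3-yl)-1-[(1S,2S,3S)-2-hydroxy-3-(prop-1-en-2-yl)cyclopentyl]propan-1-one
Conditions: 20 (3 equiv), PdCl2(PPh3)2 (5 mol %), toluene/THF, rt; aq. HCl work-up
Reagents that add atoms: none
Why: Fukuyama coupling of the thioester with the alkylzinc under zerovalent palladium catalysis, as in step 11.

Step 19
Reactants: 34 3-(furan-3-yl)-1-[(1S,2S,3S)-2-hydroxy-3-(prop-1-en-2-yl)cyclopentyl]propan-1-one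
Product: 35 (1R)-3-(furan-3-yl)-1-[(1R,2S,3S)-2-hydroxy-3-(prop-1-en-2-yl)cyclopentyl]propan-1-ol
Conditions: Et2BOMe, THF/MeOH (4:1), −78 °C; NaBH4; then MeOH azeotrope
Reagents that add atoms: none
Why: Narasaka–Prasad reduction through the boron chelate, as in step 12, should give the 1,3-syn diol with the (R) side-chain carbinol.

Step 20
Reactants: 35 (1R)-3-(furan-3-yl)-1-[(1R,2S,3S)-2-hydroxy-3-(prop-1-en-2-yl)cyclopentyl]propan-1-ol
Product: 38 (2Z)-2-{(3R)-3-hydroxy-3-[(1R,2S,3S)-2-hydroxy-3-(prop-1-en-2-yl)cyclopentyl]propyl}but-2-ene-1,4-diol, via right-half endoperoxide 36 (not isolated), via right-half cis-enedial 37 (not isolated)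
Conditions: O2, tetraphenylporphyrin (cat.), visible light, CH2Cl2, −78 °C; Me2S, −78 → 0 °C; then CeCl3·7H2O, NaBH4, MeOH, −40 → 0 °C
Reagents that add atoms: dioxygen, O=O
Why: Singlet-oxygen [4+2] cycloaddition to the furan, Me2S reduction and Luche reduction, as in step 13, with the Z geometry taken from the furan ring.

Step 21
Reactants: 38 (2Z)-2-{(3R)-3-hydroxy-3-[(1R,2S,3S)-2-hydroxy-3-(prop-1-en-2-yl)cyclopentyl]propyl}but-2-ene-1,4-diol
Product: 40 (1S,2S,5S)-2-[(2R,5Z)-5-(2-chloroethylidene)oxan-2-yl]-5-(prop-1-en-2-yl)cyclopentan-1-ol, via right-half bis(allylic chloride) 39 (not isolated)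
Conditions: MsCl, 2,4,6-collidine, LiCl, DMF, 0 °C; aqueous work-up; then NaH, THF (0.01 M), 0 °C → rt
Reagents that add atoms: lithium chloride, [Li+].[Cl-]; methanesulfonyl chloride, CS(=O)(=O)Cl
Why: Selective allylic chlorination and 6-exo-tet Williamson etherification, as in step 14.

Step 22
Reactants: 29 (1S,2S,5R)-2-{(2R,5Z)-5-[2-(phenylsulfonyl)ethylidene]oxan-2-yl}-5-(prop-1-en-2-yl)cyclopentan-1-ol; 40 (1S,2S,5S)-2-[(2R,5Z)-5-(2-chloroethylidene)oxan-2-yl]-5-(prop-1-en-2-yl)cyclopentan-1-ol
Product: 41 coupled sulfone (left and right halves joined at the central CH2–CH2 bond; PhSO2 on the left central carbon; epimers at that carbon)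
Conditions: 29, n-BuLi (2 equiv), THF/HMPA, −78 °C; 40 pre-treated with LiHMDS (1 equiv), THF, −78 °C; combine, −78 → −30 °C; aq. NH4Cl
Reagents that add atoms: none
Why: Julia-type sulfone alkylation, in which the α-sulfonyl allyl carbanion (formed beside the lithium alkoxide) should displace the primary allylic chloride of the pre-formed alkoxide of 40 at its α-carbon (SN2), joining the halves at the central CH2–CH2 bond; the sulfone-bearing centre is removed in the next step.

Step 23
Reactants: 41 coupled sulfone
Product: 42 CNP0267443.2 (target)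
Conditions: PdCl2(dppp) (5 mol %), LiBHEt3, THF, 0 °C → rt
Reagents that add atoms: none
Why: Palladium-catalysed hydride desulfonylation (Tsuji–Trost-type ionisation to a π-allyl complex by zerovalent palladium and hydride delivery to the less substituted terminus) should replace the sulfonyl group by hydrogen with retention of the position and Z geometry of the trisubstituted alkene.

**Compound list**

1 | 2-methylallylmagnesium chloride | C=C(C)C[Mg]Cl | starting material
2 | dichlorodimethylsilane | C[Si](C)(Cl)Cl | starting material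
3 | chlorodimethyl(2-methylallyl)silane | C=C(C)C[Si](C)(C)Cl | intermediate
4 | (R)-4-benzyloxazolidin-2-one | O=C1OC[C@@H](Cc2ccccc2)N1 | starting material
5 | bromoacetyl bromide | O=C(Br)CBr | starting material
6 | (R)-4-benzyl-3-(bromoacetyl)oxazolidin-2-one | O=C1OC[C@@H](Cc2ccccc2)N1C(=O)CBr | intermediate
7 | acrolein | C=CC=O | starting material
8 | (R)-4-benzyl-3-[(2R,3S)-2-bromo-3-hydroxypent-4-enoyl]oxazolidin-2-one | O=C1OC[C@@H](Cc2ccccc2)N1C(=O)[C@H](Br)[C@@H](O)C=C | intermediate
9 | dimethyl(2-methylallyl)silyl ether of 8 (2R,3S) | O=C1OC[C@@H](Cc2ccccc2)N1C(=O)[C@H](Br)[C@@H](O[Si](C)(C)CC(C)=C)C=C | intermediate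
10 | (R)-4-benzyl-3-{(2R)-bromo[(6S)-2,2,4-trimethyl-3,6-dihydro-2H-1,2-oxasilin-6-yl]acetyl}oxazolidin-2-one | O=C1OC[C@@H](Cc2ccccc2)N1C(=O)[C@H](Br)[C@@H]2C=C(C)C[Si](C)(C)O2 | intermediate
11 | ethylene | C=C | starting material
12 | bicyclic tertiary bromide: cis-fused 5-bromo-3,3,5-trimethyl-2-oxa-3-silabicyclo[4.3.0]nonane with the imide carbonyl on C9 (epimers at C5 and C9) | O=C(N2[C@H](Cc3ccccc3)COC2=O)C1CC[C@H]4[C@@H]1O[Si](C)(C)CC4(C)Br | intermediate
13 | bromodimethylsilyl ether of 14 | C=C(C)[C@H]1CCC(C(=O)N2[C@H](Cc3ccccc3)COC2=O)[C@H]1O[Si](C)(C)Br | intermediate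
14 | (R)-4-benzyl-3-{[(2S,3R)-2-hydroxy-3-(prop-1-en-2-yl)cyclopentyl]carbonyl}oxazolidin-2-one (C1 epimers; OH cis to isopropenyl) | C=C(C)[C@H]1CCC(C(=O)N2[C@H](Cc3ccccc3)COC2=O)[C@H]1O | intermediate
15 | 3-bromofuran | Brc1ccoc1 | starting material
16 | oxirane | C1CO1 | starting material
17 | furan-3-yllithium | [Li]c1ccoc1 | intermediate
18 | 2-(furan-3-yl)ethanol | OCCc1ccoc1 | intermediate
19 | 3-(2-iodoethyl)furan | ICCc1ccoc1 | intermediate
20 | [2-(furan-3-yl)ethyl]zinc iodide | I[Zn]CCc1ccoc1 | intermediate
21 | S-ethyl (1S,2S,3R)-2-hydroxy-3-(prop-1-en-2-yl)cyclopentane-1-carbothioate | C=C(C)[C@H]1CC[C@H](C(=O)SCC)[C@H]1O | intermediate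
22 | 3-(furan-3-yl)-1-[(1S,2S,3R)-2-hydroxy-3-(prop-1-en-2-yl)cyclopentyl]propan-1-one | C=C(C)[C@H]1CC[C@H](C(=O)CCc2ccoc2)[C@H]1O | intermediate
23 | (1R)-3-(furan-3-yl)-1-[(1R,2S,3R)-2-hydroxy-3-(prop-1-en-2-yl)cyclopentyl]propan-1-ol | C=C(C)[C@H]1CC[C@H]([C@H](O)CCc2ccoc2)[C@H]1O | intermediate
24 | furan endoperoxide of 23 (2,3,7-trioxabicyclo[2.2.1]hept-5-ene, side chain on C5) | C=C(C)[C@H]1CC[C@H]([C@H](O)CCC2=CC3OOC2O3)[C@H]1O | intermediate
25 | cis-enedial from 23 ((Z)-2-substituted but-2-enedial) | C=C(C)[C@H]1CC[C@H]([C@H](O)CC/C(C=O)=C/C=O)[C@H]1O | intermediate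
26 | (2Z)-2-{(3R)-3-hydroxy-3-[(1R,2S,3R)-2-hydroxy-3-(prop-1-en-2-yl)cyclopentyl]propyl}but-2-ene-1,4-diol | C=C(C)[C@H]1CC[C@H]([C@H](O)CC/C(CO)=C/CO)[C@H]1O | intermediate
27 | bis(allylic chloride) of 26 (both CH2OH replaced by CH2Cl) | C=C(C)[C@H]1CC[C@H]([C@H](O)CC/C(CCl)=C/CCl)[C@H]1O | intermediate
28 | (1S,2S,5R)-2-[(2R,5Z)-5-(2-chloroethylidene)oxan-2-yl]-5-(prop-1-en-2-yl)cyclopentan-1-ol | C=C(C)[C@H]1CC[C@H]([C@H]2CC/C(=C/CCl)CO2)[C@H]1O | intermediate
29 | (1S,2S,5R)-2-{(2R,5Z)-5-[2-(phenylsulfonyl)ethylidene]oxan-2-yl}-5-(prop-1-en-2-yl)cyclopentan-1-ol | C=C(C)[C@H]1CC[C@H]([C@H]2CC/C(=C/CS(=O)(=O)c3ccccc3)CO2)[C@H]1O | intermediate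
30 | ring-opened fluorosilane: (R)-4-benzyl-3-[(2R,3S,4Z)-2-bromo-6-(fluorodimethylsilyl)-3-hydroxy-5-methylhex-4-enoyl]oxazolidin-2-one | O=C1OC[C@@H](Cc2ccccc2)N1C(=O)[C@H](Br)[C@@H](O)/C=C(/C)C[Si](C)(C)F | intermediate
31 | tertiary bromide: 2-hydroxycyclopentyl imide with a 2-bromo-1-(fluorodimethylsilyl)propan-2-yl group on C3, trans to OH (epimers at C1 and at the bromide carbon) | O=C(N2[C@H](Cc3ccccc3)COC2=O)C1CC[C@@H](C(C)(Br)C[Si](C)(C)F)[C@@H]1O | intermediate
32 | (R)-4-benzyl-3-{[(2S,3S)-2-hydroxy-3-(prop-1-en-2-yl)cyclopentyl]carbonyl}oxazolidin-2-one (C1 epimers; OH trans to isopropenyl) | C=C(C)[C@@H]1CCC(C(=O)N2[C@H](Cc3ccccc3)COC2=O)[C@H]1O | intermediate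
33 | S-ethyl (1S,2S,3S)-2-hydroxy-3-(prop-1-en-2-yl)cyclopentane-1-carbothioate | C=C(C)[C@@H]1CC[C@H](C(=O)SCC)[C@H]1O | intermediate
34 | 3-(furan-3-yl)-1-[(1S,2S,3S)-2-hydroxy-3-(prop-1-en-2-yl)cyclopentyl]propan-1-one | C=C(C)[C@@H]1CC[C@H](C(=O)CCc2ccoc2)[C@H]1O | intermediate
35 | (1R)-3-(furan-3-yl)-1-[(1R,2S,3S)-2-hydroxy-3-(prop-1-en-2-yl)cyclopentyl]propan-1-ol | C=C(C)[C@@H]1CC[C@H]([C@H](O)CCc2ccoc2)[C@H]1O | intermediate
36 | right-half endoperoxide (furan endoperoxide of 35) | C=C(C)[C@@H]1CC[C@H]([C@H](O)CCC2=CC3OOC2O3)[C@H]1O | intermediate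
37 | right-half cis-enedial from 35 | C=C(C)[C@@H]1CC[C@H]([C@H](O)CC/C(C=O)=C/C=O)[C@H]1O | intermediate
38 | (2Z)-2-{(3R)-3-hydroxy-3-[(1R,2S,3S)-2-hydroxy-3-(prop-1-en-2-yl)cyclopentyl]propyl}but-2-ene-1,4-diol | C=C(C)[C@@H]1CC[C@H]([C@H](O)CC/C(CO)=C/CO)[C@H]1O | intermediate
39 | right-half bis(allylic chloride) of 38 | C=C(C)[C@@H]1CC[C@H]([C@H](O)CC/C(CCl)=C/CCl)[C@H]1O | intermediate
40 | (1S,2S,5S)-2-[(2R,5Z)-5-(2-chloroethylidene)oxan-2-yl]-5-(prop-1-en-2-yl)cyclopentan-1-ol | C=C(C)[C@@H]1CC[C@H]([C@H]2CC/C(=C/CCl)CO2)[C@H]1O | intermediate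
41 | coupled sulfone: the target skeleton with a phenylsulfonyl group on the central carbon next to the left alkene (epimers at that carbon; both exocyclic alkenes Z) | C=C(C)[C@H]1CC[C@H]([C@H]2CC/C(=C/C(C/C=C3/CC[C@H]([C@H]4CC[C@@H](C(=C)C)[C@@H]4O)OC3)S(=O)(=O)c3ccccc3)CO2)[C@H]1O | intermediate
42 | CNP0267443.2: left cyclopentanol (1S,2S,5R), right cyclopentanol (1S,2S,5S), both oxane C2 centres R, both exocyclic alkenes Z | C=C(C)[C@H]1CC[C@H]([C@H]2CC/C(=C/CC/C=C3/CC[C@H]([C@H]4CC[C@@H](C(=C)C)[C@@H]4O)OC3)CO2)[C@H]1O | target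

**Count and risks**

Total step count: 23. Longest linear sequence: 13 steps (steps 2–6, 10–15, 22 and 23, from 4).

Step 6 (the same chemistry recurs in step 16). Capture of the imide-stabilised radical by ethylene may be too slow, so that 3-exo closure with 1,2-alkenyl shift, hydrogen abstraction or repeated ethylene insertion compete with the annulation. The fallback sets out from 10. The gas is replaced by vinylboronic acid pinacol ester, a liquid and a much faster trap for carbonyl-substituted radicals, under the same light-driven conditions and the same HF·pyridine work-up. This should give the borylated cyclopentanol F1, which carries the boronate on the ring carbon next to the isopropenyl-bearing carbon. Radical protodeboronation of the borylated cyclopentanol F1 (exchange of pinacol for catechol, then 4-tert-butylcatechol as hydrogen donor with Et3B/air initiation) removes boron and comes back to the route at 14.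

Step 22. Proton transfer from the free hydroxyls may quench the sulfonyl carbanion, and O-alkylation or elimination may compete with C-alkylation. The fallback sets out from 29 and 40. Both cyclopentanols are silylated (TESCl, imidazole) to the sulfone triethylsilyl ether F2 and the chloride triethylsilyl ether F3. The simple monoanion of F2 (n-BuLi, 1 equiv, THF/HMPA, −78 °C) is alkylated with F3 to the bis-silylated coupled sulfone F4. HF·pyridine then removes both silyl groups and comes back to the route at 41.

Step 13 (and its twin, step 20). The cis-enedial may isomerise to the E isomer, be trapped as cyclic acetals by the neighbouring carbinol, or undergo 1,4-reduction. The fallback sets out from 23. Photo-oxygenation in the presence of iPr2NEt (base-induced rearrangement of the endoperoxide) should give the stable γ-hydroxybutenolide F5. NaBH4 reduces its masked aldehyde and the hydroxy acid relactonises to the butenolide F6. DIBAL-H reduces the butenolide F6 to the (Z)-diol and comes back to the route at 26; the Z geometry is now held by a lactone ring until the last reduction.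

Further compounds
F1 | step 6 | borylated cyclopentanol: 14 with a pinacolboronate on the ring CH next to the isopropenyl-bearing carbon (epimers at C1 and at the boron-bearing carbon) | C=C(C)[C@H]1C(B2OC(C)(C)C(C)(C)O2)CC(C(=O)N3[C@H](Cc4ccccc4)COC3=O)[C@H]1O
F2 | step 22 | sulfone triethylsilyl ether: 29 with its cyclopentanol as OSiEt3 | C=C(C)[C@H]1CC[C@H]([C@H]2CC/C(=C/CS(=O)(=O)c3ccccc3)CO2)[C@H]1O[Si](CC)(CC)CC
F3 | step 22 | chloride triethylsilyl ether: 40 with its cyclopentanol as OSiEt3 | C=C(C)[C@@H]1CC[C@H]([C@H]2CC/C(=C/CCl)CO2)[C@H]1O[Si](CC)(CC)CC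
F4 | step 22 | bis-silylated coupled sulfone: 41 with both cyclopentanols as OSiEt3 | C=C(C)[C@H]1CC[C@H]([C@H]2CC/C(=C/C(C/C=C3/CC[C@H]([C@H]4CC[C@@H](C(=C)C)[C@@H]4O[Si](CC)(CC)CC)OC3)S(=O)(=O)c3ccccc3)CO2)[C@H]1O[Si](CC)(CC)CC
F5 | step 13 | γ-hydroxybutenolide: 5-hydroxy-4-substituted furan-2(5H)-one in place of the furan of 23 | C=C(C)[C@H]1CC[C@H]([C@H](O)CCC2=CC(=O)OC2O)[C@H]1O
F6 | step 13 | butenolide: 4-substituted furan-2(5H)-one in place of the furan of 23 | C=C(C)[C@H]1CC[C@H]([C@H](O)CCC2=CC(=O)OC2)[C@H]1O
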